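**Strategy.** The γ-lactone is read as the adduct of a carbonyl ylide: its C7–O–C19 unit is the three-atom dipole and C8=C17 the two-atom partner. A 3-oxidopyrylium (ring O, C7, C6, C5, C4, C19) should add across the Z-ethylidene group of a cyclic carbonate spanning O8/O9, forming C19–C17 and C7–C8 and setting C7, C8 and C17 in one event; the carbonate ring, fixed on carvone-derived C9, steers the face. The surplus C4–C19 bond is then cut by Baeyer–Villiger oxidation, which turns C19 into the lactone carbon and frees C4 for a Takai/Nozaki–Hiyama–Kishi closure of the ten-membered ring.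

Key step: step 17

Remark on numbering: briarane numbering is used (ten-membered ring C1–C10; cyclohexane C1, C10–C14; lactone C7–O–C19(=O)–C17(C18)–C8; C15 on C1, C16 on C5, C20 on C11). β is the cyclohexane face carrying C15, α the opposite face.
Assumption: the target is taken as drawn, (1R,2S,7S,8S,9S,10S,11S,12R,14S,17R), with C3=C4 trans and C4 cis to C7 on C5=C6.

Step 1
Reactants: 1 (S)-(+)-carvone
Product: 2 6-(hydroxymethyl)carvone
Conditions: LiN(iPr)2, THF, −78 °C; monomeric CH2O (gas, from cracked paraformaldehyde), −78 → −40 °C; aq NH4Cl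
Reagents that add atoms: formaldehyde, C=O
Why: Kinetic deprotonation at the α′ carbon (carvone C6 = C1) gives the cross-conjugated lithium enolate, which should undergo aldol addition to formaldehyde mainly anti to the isopropenyl group; the C1 configuration is erased again in step 3.

Step 2
Reactants: 2 6-(hydroxymethyl)carvone
Product: 3 triethylsilyl ether of 2
Conditions: Et3SiCl, imidazole, CH2Cl2, 0 °C
Reagents that add atoms: chlorotriethylsilane, CC[Si](Cl)(CC)CC
Why: Standard silylation of the primary alcohol, with Et3Si chosen because a primary Et3Si ether can later be oxidised directly to the aldehyde under Swern conditions (step 24).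

Step 3
Reactants: 3 triethylsilyl ether of 2
Product: 4 quaternary enone (C15 trans, C2 arm cis to isopropenyl)
Conditions: LiN(iPr)2, THF, −78 °C; MeI, DMPU, −78 → −30 °C
Reagents that add atoms: iodomethane, CI
Why: Enolate alkylation creates quaternary C1 by 1,2-induction, since the C14 isopropenyl group turns axial beside the substituted enolate carbon and MeI should enter from the opposite face, leaving CH3 trans and CH2OSiEt3 cis to isopropenyl.

Step 4
Reactants: 4 quaternary enone
Product: 5 11β,12β-epoxy ketone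
Conditions: 30% H2O2, NaOH (0.2 equiv), MeOH, 0 °C
Reagents that add atoms: hydrogen peroxide, OO
Why: Weitz–Scheffer nucleophilic epoxidation, in which axial attack of HOO− at C12 on the conformer with equatorial isopropenyl should place the epoxide oxygen trans to the C14 substituent (β face), as with carvone itself.

Step 5
Reactants: 5 11β,12β-epoxy ketone
Product: 7 14α-acetate, via methoxy hydroperoxide 6 (not isolated)
Conditions: O3, CH2Cl2/MeOH, NaHCO3, −78 °C; then Ac2O, Et3N, DMAP (cat.), CH2Cl2, 0 °C → rt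
Reagents that add atoms: ozone, [O-][O+]=O; methanol, CO
Why: Ozonolysis of the only C=C bond in methanol gives the α-methoxy hydroperoxide, whose peracetate should undergo Criegee rearrangement with migration of C14 to oxygen with retention, turning isopropenyl into the 14α-acetoxy group.

Step 6
Reactants: 7 14α-acetate
Product: 8 14α-alcohol
Conditions: K2CO3 (0.2 equiv), MeOH, 0 °C
Reagents that add atoms: none
Why: Base-catalysed transesterification removes the acetate, while catalytic carbonate at 0 °C should spare the Et3Si ether and the epoxy ketone (C1 is quaternary, so β-elimination is impossible).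

Step 7
Reactants: 8 14α-alcohol
Product: 9 14α-O-TBS epoxy ketone
Conditions: tBuMe2SiOTf, 2,6-lutidine, CH2Cl2, −78 → 0 °C
Reagents that add atoms: tert-butyldimethylsilyl triflate, CC(C)(C)[Si](C)(C)OS(=O)(=O)C(F)(F)F
Why: Silyl triflate silylation is the standard way to protect a hindered secondary alcohol next to a quaternary carbon.

Step 8
Reactants: 9 14α-O-TBS epoxy ketone
Product: 10 allylic alcohol (C10=C11, 12β-OH)
Conditions: N2H4·H2O, AcOH (cat.), MeOH, 0 °C → rt
Reagents that add atoms: none
Why: Wharton transposition, in which the epoxy hydrazone opens to an alkenyl diazene that loses N2, moving the oxygen to C12 with retention (β) and the double bond to C10=C11.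

Step 9
Reactants: 10 allylic alcohol
Product: 11 12β-O-(but-2-ynyl) ether
Conditions: NaH, 1-bromobut-2-yne, Bu4NI (cat.), THF, 0 °C → rt
Reagents that add atoms: 1-bromobut-2-yne, CC#CCBr
Why: Williamson etherification of the allylic alkoxide with a propargylic bromide; the trans-1,3 relation of O12 and O14 should suppress silyl migration.

Step 10
Reactants: 11 12β-O-(but-2-ynyl) ether
Product: 12 (9S,10S) propargylic alcohol
Conditions: n-BuLi, THF, −78 → −60 °C; aq NH4Cl
Reagents that add atoms: none
Why: [2,3]-Wittig rearrangement of the α-oxy propargylic carbanion, in which suprafacial transfer from the 12β-oxygen sets C10 (new C9–C10 bond on the β face, cis to C15) and moves the alkene to C11=C12, while the envelope transition state with the alkynyl group exo on this ring-Z allyl unit should give the syn (9S) carbinol.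

Step 11
Reactants: 12 propargylic alcohol
Product: 13 (Z)-ethylidene cyclic carbonate
Conditions: AgOAc (10 mol %), DBU, CO2 (1 MPa), toluene, rt
Reagents that add atoms: carbon dioxide, O=C=O
Why: Silver-catalysed carboxylative cyclisation, in which the propargylic carbonate anion adds 5-exo-dig anti to the silver-activated alkyne and protodemetalation should give only the Z-alkylidene carbonate (CH3 cis to O8).

Step 12
Reactants: 14 furan-3-ylmethanol
Product: 15 3-(hydroxymethyl)furan-2-carbaldehyde
Conditions: n-BuLi (2.2 equiv), THF, −78 → 0 °C; DMF, −78 °C → rt; aq NH4Cl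
Reagents that add atoms: N,N-dimethylformamide, CN(C)C=O
Why: Alkoxide-directed ortho-lithiation of the dianion at furan C2 followed by formylation.

Step 13
Reactants: 15 3-(hydroxymethyl)furan-2-carbaldehyde
Product: 16 TBS ether of 15
Conditions: tBuMe2SiCl, imidazole, CH2Cl2, 0 °C → rt
Reagents that add atoms: tert-butylchlorodimethylsilane, CC(C)(C)[Si](C)(C)Cl
Why: Standard silylation of the primary alcohol that becomes the C16 oxygen.

Step 14
Reactants: 16 TBS ether of 15
Product: 17 2-furylmethanol
Conditions: NaBH4, MeOH, 0 °C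
Reagents that add atoms: none
Why: Chemoselective hydride reduction of the aldehyde gives the furfuryl alcohol needed for the Achmatowicz rearrangement.

Step 15
Reactants: 17 2-furylmethanol
Product: 18 6-hydroxypyranone
Conditions: NBS, NaHCO3, NaOAc, THF/H2O (4:1), 0 °C
Reagents that add atoms: water, O
Why: Achmatowicz rearrangement (oxidative furan opening and hemiacetal closure), which places the furan C3 substituent on C4 of the pyranone, the later C5 bearing C16.

Step 16
Reactants: 18 6-hydroxypyranone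
Product: 19 6-acetoxypyranone
Conditions: Ac2O, pyridine, DMAP (cat.), CH2Cl2, 0 °C
Reagents that add atoms: acetic anhydride, CC(=O)OC(C)=O
Why: Acetylation of the lactol installs the leaving group for ylide generation.

Step 17
Reactants: 13 (Z)-ethylidene cyclic carbonate; 19 6-acetoxypyranone
Product: 21 oxabicyclic cycloadduct, via oxidopyrylium ylide 20 (not isolated)
Conditions: Et3N, MeCN, 60 °C, slow addition of 19 (3 equiv)
Reagents that add atoms: none
Why: Et3N removes a C19 proton of 19 and acetate leaves from C7, giving the 3-oxidopyrylium 20, a cyclic carbonyl ylide (C7–O–C19) that adds in a concerted, suprafacial [5+2] (4π+2π, 1,3-dipolar) cycloaddition across C8=C17 of 13; the closest known reaction type is the oxidopyrylium–alkene cycloaddition with vinyl ethers and enol esters. Both new rings, the oxolane C7–O–C19–C17–C8 (the later γ-lactone) and the seven-membered carbocycle C4–C5–C6–C7–C8–C17–C19, are closed in the intermolecular cycloaddition mode, by simultaneous formation of C19–C17 and C7–C8 without a tether. Regiochemistry should follow the larger frontier-orbital coefficients: the nucleophilic β-carbon C17 of the enol carbonate bonds to the ylide terminus next to the oxido carbon (C19) and the oxygen-bearing C8 to C7, as in the 6-alkoxy adducts of vinyl ethers. C17 is fixed by the Z geometry of 13 (CH3 cis to O8), C8 by attack on the face of the planar dioxolanone anti to the C10 ring on C9, and C7/C19 by the bicycle once O8 and CH3 lie endo under the oxidoallyl unit and the bulky C9 side exo. The step needs cross-addition to outrun ylide dimerisation, which slow addition of excess 19 and the thermal reversibility of the dimer should secure; the isolated C11=C12 bond is not a competent dipolarophile.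

Step 18
Reactants: 21 oxabicyclic cycloadduct
Product: 22 8,9-diol
Conditions: K2CO3 (0.3 equiv), MeOH, 0 °C
Reagents that add atoms: none
Why: Methanolysis of the strained five-membered carbonate is done here, before any lactone exists; any oxa-Michael adduct of the α-substituted enone should revert, and the bridgehead α-carbon cannot enolise.

Step 19
Reactants: 22 8,9-diol
Product: 23 9-O-TBS ether (8-OH free)
Conditions: tBuMe2SiOTf (1.1 equiv), 2,6-lutidine, CH2Cl2, −78 °C
Reagents that add atoms: tert-butyldimethylsilyl triflate, CC(C)(C)[Si](C)(C)OS(=O)(=O)C(F)(F)F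
Why: The secondary 9-OH should be silylated selectively over the tertiary 8-OH at low temperature, which blocks O9 from later lactol or lactone exchange.

Step 20
Reactants: 23 9-O-TBS ether
Product: 25 epoxy Baeyer–Villiger lactone, via epoxy enone 24 (not isolated)
Conditions: mCPBA (3 equiv), NaHCO3, CH2Cl2, 0 °C → rt
Reagents that add atoms: 3-chloroperbenzoic acid, OOC(=O)c1cccc(Cl)c1
Why: The peracid should first epoxidise the electron-rich C11=C12 bond on the α face, anti to the large C9 branch on C10, and then effect Baeyer–Villiger oxidation of the enone with migration of the α-oxygenated bridgehead C19 (retention) in preference to the vinyl carbon, as with levoglucosenone.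

Step 21
Reactants: 25 epoxy Baeyer–Villiger lactone
Product: 26 enal lactol
Conditions: iBu2AlH (2.3 equiv), CH2Cl2, −78 °C; MeOH; aq KNaC4H4O6
Reagents that add atoms: none
Why: After deprotonation of the 8-OH, one hydride adds to the acylal carbonyl C4 and the tetrahedral aluminate, stable at −78 °C, should collapse on work-up to the C4 enal and the C19 lactol, which can close only onto O7.

Step 22
Reactants: 26 enal lactol
Product: 27 enal γ-lactone
Conditions: TEMPO (0.2 equiv), PhI(OAc)2, CH2Cl2, rt
Reagents that add atoms: none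
Why: Oxoammonium oxidation converts the lactol into the γ-lactone, while the enal, the tertiary alcohol and the silyl ethers are inert.

Step 23
Reactants: 27 enal γ-lactone
Product: 28 (3E,5E)-dienyl iodide
Conditions: CHI3, CrCl2, THF, 0 °C → rt
Reagents that add atoms: iodoform, IC(I)I
Why: Takai olefination of the enal through a geminal dichromium species should give the E-iodoalkene (C3) and tolerates lactone, epoxide and free tertiary hydroxyl.

Step 24
Reactants: 28 dienyl iodide
Product: 29 C2 aldehyde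
Conditions: (COCl)2, DMSO, CH2Cl2, −78 → −40 °C; Et3N, −78 → 0 °C
Reagents that add atoms: none
Why: Under Swern conditions a primary Et3Si ether is cleaved and oxidised in one operation to the aldehyde, while the tBuMe2Si ethers and the tertiary alcohol should remain.

Step 25
Reactants: 29 C2 aldehyde
Product: 30 ten-membered ring 2S-alcohol
Conditions: CrCl2 (10 equiv), NiCl2 (2 mol %), DMSO/THF (3:1), 0.002 M, rt
Reagents that add atoms: none
Why: Intramolecular Nozaki–Hiyama–Kishi reaction, in which the dienylchromium species (E geometry retained) adds to the non-enolisable aldehyde on quaternary C1, closing C2–C3; the 2S carbinol is expected from attack on the aldehyde conformer with the carbonyl turned away from the C1–C10 bond, which is substrate control in a medium ring.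

Step 26
Reactants: 30 ten-membered ring 2S-alcohol
Product: 31 pentaol
Conditions: HF·pyridine, pyridine, THF, 0 °C → rt
Reagents that add atoms: none
Why: Buffered fluoride removes the three tBuMe2Si ethers (O9, O14, O16) under non-basic conditions that should spare the trisubstituted epoxide and avoid lactone migration to O9.

Step 27
Reactants: 31 pentaol
Product: 32 CNP0250433.1
Conditions: Ac2O, pyridine, DMAP (cat.), CH2Cl2, 0 °C → rt
Reagents that add atoms: acetic anhydride, CC(=O)OC(C)=O
Why: Acetylation of the primary 16-OH and the secondary 2-, 9- and 14-OH groups, while the hindered tertiary 8-OH should stay free.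

**Compound list**

1 | (S)-(+)-carvone, (5S)-2-methyl-5-(prop-1-en-2-yl)cyclohex-2-en-1-one | O=C1C(C)=CC[C@H](C(C)=C)C1 | starting material
2 | 6-(hydroxymethyl)carvone (carvone C6 = C1, CH2OH = C2; mainly CH2OH trans to isopropenyl, both C1 epimers converge in step 3) | O=C1C(C)=CC[C@H](C(C)=C)[C@H]1CO | intermediate
3 | triethylsilyl ether of 2 | O=C1C(C)=CC[C@H](C(C)=C)[C@H]1CO[Si](CC)(CC)CC | intermediate
4 | 6-methyl-6-[(triethylsilyloxy)methyl]carvone; CH3 (C15) trans and CH2OSiEt3 (C2) cis to isopropenyl | O=C1C(C)=CC[C@H](C(C)=C)[C@]1(C)CO[Si](CC)(CC)CC | intermediate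
5 | C11–C12 epoxide of 4, oxygen on the β face (cis to C15, trans to isopropenyl), C10 ketone | O=C1[C@@]2(C)O[C@H]2C[C@H](C(C)=C)[C@]1(C)CO[Si](CC)(CC)CC | intermediate
6 | α-methoxy hydroperoxide at the former isopropenyl carbon of 5 | O=C1[C@@]2(C)O[C@H]2C[C@H](C(C)(OC)OO)[C@]1(C)CO[Si](CC)(CC)CC | intermediate
7 | 14α-acetoxy epoxy ketone (acetoxy in place of isopropenyl, retention) | O=C1[C@@]2(C)O[C@H]2C[C@H](OC(C)=O)[C@]1(C)CO[Si](CC)(CC)CC | intermediate
8 | 14α-hydroxy epoxy ketone | O=C1[C@@]2(C)O[C@H]2C[C@H](O)[C@]1(C)CO[Si](CC)(CC)CC | intermediate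
9 | 14α-O-TBS epoxy ketone | O=C1[C@@]2(C)O[C@H]2C[C@H](O[Si](C)(C)C(C)(C)C)[C@]1(C)CO[Si](CC)(CC)CC | intermediate
10 | cyclohexenol: C10=C11 (11-CH3), 12β-OH, 14α-OTBS, 1β-CH3, 1α-CH2OSiEt3 | C1=C(C)[C@@H](O)C[C@H](O[Si](C)(C)C(C)(C)C)[C@]1(C)CO[Si](CC)(CC)CC | intermediate
11 | 12β-O-(but-2-yn-1-yl) ether of 10 | C1=C(C)[C@@H](OCC#CC)C[C@H](O[Si](C)(C)C(C)(C)C)[C@]1(C)CO[Si](CC)(CC)CC | intermediate
12 | (9S,10S) propargylic alcohol: 10β-[CH(OH)–C≡C–CH3] (C9, C8, C17, C18), C11=C12 | CC#C[C@@H](O)[C@H]1C(C)=CC[C@H](O[Si](C)(C)C(C)(C)C)[C@]1(C)CO[Si](CC)(CC)CC | intermediate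
13 | (Z)-4-ethylidene-1,3-dioxolan-2-one on O8/O9: exocyclic C8=C17 with CH3 cis to O8, C9 (S) carrying the cyclohexenyl unit | C/C=C2\OC(=O)O[C@H]2[C@H]1C(C)=CC[C@H](O[Si](C)(C)C(C)(C)C)[C@]1(C)CO[Si](CC)(CC)CC | intermediate
14 | furan-3-ylmethanol | OCc1ccoc1 | starting material
15 | 3-(hydroxymethyl)furan-2-carbaldehyde | O=Cc1occc1CO | intermediate
16 | 3-[(tert-butyldimethylsilyloxy)methyl]furan-2-carbaldehyde | O=Cc1occc1CO[Si](C)(C)C(C)(C)C | intermediate
17 | {3-[(tert-butyldimethylsilyloxy)methyl]furan-2-yl}methanol | OCc1occc1CO[Si](C)(C)C(C)(C)C | intermediate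
18 | 6-hydroxy-4-[(tert-butyldimethylsilyloxy)methyl]-2H-pyran-3(6H)-one (racemic lactol) | O=C1COC(O)C=C1CO[Si](C)(C)C(C)(C)C | intermediate
19 | 6-acetoxy-4-[(tert-butyldimethylsilyloxy)methyl]-2H-pyran-3(6H)-one (racemic) | CC(=O)OC1OCC(=O)C(CO[Si](C)(C)C(C)(C)C)=C1 | intermediate
20 | 4-[(tert-butyldimethylsilyloxy)methyl]-3-oxidopyrylium (pyrylium C2 = C19, C3 = C4, C4 = C5, C5 = C6, C6 = C7) | [O-]c1c[o+]ccc1CO[Si](C)(C)C(C)(C)C | intermediate
21 | cycloadduct: 8-oxabicyclo[3.2.1]oct-3-en-2-one (C4 ketone, C5=C6, bridgeheads C7 and C19, 17-CH3) spiro-fused at C8 to the O8/O9 carbonate; O8 and CH3 endo, C9 exo; 7S,8S,17S | O=C1C(CO[Si](C)(C)C(C)(C)C)=C[C@@H]2O[C@H]1[C@H](C)[C@]23OC(=O)O[C@H]3[C@H]4C(C)=CC[C@H](O[Si](C)(C)C(C)(C)C)[C@]4(C)CO[Si](CC)(CC)CC | intermediate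
22 | 8,9-diol of the cycloadduct | O=C1C(CO[Si](C)(C)C(C)(C)C)=C[C@@H]2O[C@H]1[C@H](C)[C@@]2(O)[C@@H](O)[C@H]4C(C)=CC[C@H](O[Si](C)(C)C(C)(C)C)[C@]4(C)CO[Si](CC)(CC)CC | intermediate
23 | 9-O-TBS ether of 22 (8-OH free) | O=C1C(CO[Si](C)(C)C(C)(C)C)=C[C@@H]2O[C@H]1[C@H](C)[C@@]2(O)[C@@H](O[Si](C)(C)C(C)(C)C)[C@H]4C(C)=CC[C@H](O[Si](C)(C)C(C)(C)C)[C@]4(C)CO[Si](CC)(CC)CC | intermediate
24 | 11α,12α-epoxide of 23 (enone intact) | O=C1C(CO[Si](C)(C)C(C)(C)C)=C[C@@H]2O[C@H]1[C@H](C)[C@@]2(O)[C@@H](O[Si](C)(C)C(C)(C)C)[C@H]4[C@]5(C)O[C@@H]5C[C@H](O[Si](C)(C)C(C)(C)C)[C@]4(C)CO[Si](CC)(CC)CC | intermediate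
25 | Baeyer–Villiger lactone: C19–O–C4(=O) acylal (2,9-dioxabicyclo[4.2.1]non-4-en-3-one core), 11α,12α-epoxide | O=C1C(CO[Si](C)(C)C(C)(C)C)=C[C@@H]2O[C@H](O1)[C@H](C)[C@@]2(O)[C@@H](O[Si](C)(C)C(C)(C)C)[C@H]4[C@]5(C)O[C@@H]5C[C@H](O[Si](C)(C)C(C)(C)C)[C@]4(C)CO[Si](CC)(CC)CC | intermediate
26 | enal lactol: C4 aldehyde on C5=C6 (CHO cis to C7), C19 lactol (anomers) | O=C/C(CO[Si](C)(C)C(C)(C)C)=C\[C@@H]1OC(O)[C@H](C)[C@@]1(O)[C@@H](O[Si](C)(C)C(C)(C)C)[C@H]4[C@]5(C)O[C@@H]5C[C@H](O[Si](C)(C)C(C)(C)C)[C@]4(C)CO[Si](CC)(CC)CC | intermediate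
27 | enal γ-lactone (7S,8S,17R) | O=C/C(CO[Si](C)(C)C(C)(C)C)=C\[C@@H]1OC(=O)[C@H](C)[C@@]1(O)[C@@H](O[Si](C)(C)C(C)(C)C)[C@H]4[C@]5(C)O[C@@H]5C[C@H](O[Si](C)(C)C(C)(C)C)[C@]4(C)CO[Si](CC)(CC)CC | intermediate
28 | (3E,5E)-dienyl iodide (iodine on C3) | I/C=C/C(CO[Si](C)(C)C(C)(C)C)=C\[C@@H]1OC(=O)[C@H](C)[C@@]1(O)[C@@H](O[Si](C)(C)C(C)(C)C)[C@H]4[C@]5(C)O[C@@H]5C[C@H](O[Si](C)(C)C(C)(C)C)[C@]4(C)CO[Si](CC)(CC)CC | intermediate
29 | C2 aldehyde of the dienyl iodide | I/C=C/C(CO[Si](C)(C)C(C)(C)C)=C\[C@@H]1OC(=O)[C@H](C)[C@@]1(O)[C@@H](O[Si](C)(C)C(C)(C)C)[C@H]4[C@]5(C)O[C@@H]5C[C@H](O[Si](C)(C)C(C)(C)C)[C@]4(C)C=O | intermediate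
30 | briarane core, 2S-alcohol, 9,14,16-tris-O-TBS, 8-OH free | CC(C)(C)[Si](C)(C)OCC1=C/[C@@H]2OC(=O)[C@H](C)[C@@]2(O)[C@@H](O[Si](C)(C)C(C)(C)C)[C@H]2[C@]3(C)O[C@@H]3C[C@H](O[Si](C)(C)C(C)(C)C)[C@]2(C)[C@@H](O)\C=C\1 | intermediate
31 | 2,8,9,14,16-pentaol | OCC1=C/[C@@H]2OC(=O)[C@H](C)[C@@]2(O)[C@@H](O)[C@H]2[C@]3(C)O[C@@H]3C[C@H](O)[C@]2(C)[C@@H](O)\C=C\1 | intermediate
32 | CNP0250433.1 (2,9,14,16-tetraacetate, 8-OH free) | CC(=O)OCC1=C/[C@@H]2OC(=O)[C@H](C)[C@@]2(O)[C@@H](OC(C)=O)[C@H]2[C@]3(C)O[C@@H]3C[C@H](OC(C)=O)[C@]2(C)[C@@H](OC(C)=O)\C=C\1 | target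

**Step count.** Total: 27 steps. Longest linear sequence: 22 steps (steps 1–11, 17–27); the pyranone branch is steps 12–16.

**Steps most likely to fail**

Step 17. The cross-cycloaddition of the C5-substituted ylide with the hindered, only moderately electron-rich enol carbonate may be slower than ylide dimerisation, or the endo/exo preference may be weak. The fallback sets out from 13 and comes back at 21: the unsubstituted ylide is used in large excess and C16 is attached afterwards. Commercial furfuryl alcohol F1 is converted by Achmatowicz rearrangement (NBS, NaHCO3, THF/H2O) into 6-hydroxy-2H-pyran-3(6H)-one F2 and acetylated to 6-acetoxy-2H-pyran-3(6H)-one F3. With Et3N this gives the parent 3-oxidopyrylium F4 (not isolated), which should add to 13 in the same sense to give the C16-free cycloadduct F5. Morita–Baylis–Hillman hydroxymethylation of its enone (aqueous CH2O, imidazole, THF) would give the C5-hydroxymethyl enone F6, and tBuMe2SiCl/imidazole returns 21.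

Step 25. Ring closure may be outrun by oligomerisation, or the dienylchromium may add to the wrong face of the C2 aldehyde. The fallback sets out from 29 and comes back at 30, and it answers the facial problem: the 2-epimeric macrocycle F7 is oxidised (Dess–Martin periodinane, NaHCO3) to the macrocyclic dienone F8. This is reduced under reagent control by Corey–Bakshi–Shibata reduction ((R)-2-methyl-CBS-oxazaborolidine, BH3·SMe2, with the quaternary C1 flank as the large group) to 30.

Step 10. The quaternary C1 next to the reacting alkene terminus may force the alkynyl group into the endo position of the envelope transition state, giving the 9R carbinol. The fallback sets out from 11 and comes back at 12; the rearrangement still fixes C10. The 9-epimeric propargylic alcohol F9 (or the epimer mixture) is oxidised with Dess–Martin periodinane to the ynone F10, and C9 is then set by asymmetric transfer hydrogenation (RuCl(p-cymene)[(S,S)-TsDPEN], iPrOH) to give 12.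

Further compounds
F1 | step 17 | furfuryl alcohol | OCc1ccco1
F2 | step 17 | 6-hydroxy-2H-pyran-3(6H)-one | O=C1COC(O)C=C1
F3 | step 17 | 6-acetoxy-2H-pyran-3(6H)-one | CC(=O)OC1OCC(=O)C=C1
F4 | step 17 | 3-oxidopyrylium | [O-]c1c[o+]ccc1
F5 | step 17 | C16-free cycloadduct | O=C1C=C[C@@H]2O[C@H]1[C@H](C)[C@]23OC(=O)O[C@H]3[C@H]4C(C)=CC[C@H](O[Si](C)(C)C(C)(C)C)[C@]4(C)CO[Si](CC)(CC)CC
F6 | step 17 | C5-hydroxymethyl enone | O=C1C(CO)=C[C@@H]2O[C@H]1[C@H](C)[C@]23OC(=O)O[C@H]3[C@H]4C(C)=CC[C@H](O[Si](C)(C)C(C)(C)C)[C@]4(C)CO[Si](CC)(CC)CC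
F7 | step 25 | 2-epimeric macrocycle (2R alcohol) | CC(C)(C)[Si](C)(C)OCC1=C/[C@@H]2OC(=O)[C@H](C)[C@@]2(O)[C@@H](O[Si](C)(C)C(C)(C)C)[C@H]2[C@]3(C)O[C@@H]3C[C@H](O[Si](C)(C)C(C)(C)C)[C@]2(C)[C@H](O)\C=C\1
F8 | step 25 | macrocyclic dienone (C2 ketone) | CC(C)(C)[Si](C)(C)OCC1=C/[C@@H]2OC(=O)[C@H](C)[C@@]2(O)[C@@H](O[Si](C)(C)C(C)(C)C)[C@H]2[C@]3(C)O[C@@H]3C[C@H](O[Si](C)(C)C(C)(C)C)[C@]2(C)C(=O)\C=C\1
F9 | step 10 | 9-epimeric propargylic alcohol (9R,10S) | CC#C[C@H](O)[C@H]1C(C)=CC[C@H](O[Si](C)(C)C(C)(C)C)[C@]1(C)CO[Si](CC)(CC)CC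
F10 | step 10 | ynone (C9 ketone) | CC#CC(=O)[C@H]1C(C)=CC[C@H](O[Si](C)(C)C(C)(C)C)[C@]1(C)CO[Si](CC)(CC)CC
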